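In a one-step world, with L going reversibly to Q, the telling number is the L left rather than the Q made: a plateau holds a fixed ratio of Q to L, an equilibrium constant, and that ratio follows the van't Hoff law in temperature.

| flask | L | E | temperature | remark | time |
|---|---|---|---|---|---|
| maple | 0.20 M | 0.065 mM | 60 °C | run made earlier |  |
| elm | 0.20 M | 0.098 mM | 90 °C | run made earlier |  |
| ash | 0.30 M | 0.13 mM | 60 °C | run made earlier |  |
| beta | 0.20 M | 0.13 mM | 90 °C |  | 3.0 d |
| eta | 0.20 M | 0.13 mM | 65 °C |  | 3.0 d |
| gamma | 0.20 M | 0.13 mM | 115 °C |  | 3.0 d |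

| run | time / d | Q / % | L / % |
|---|---|---|---|
| maple | 1.04 | 4.2 | 3.6 |
| maple | 1.67 | 4.8 | 3.2 |
| maple | 2.00 | 5.5 | 2.8 |
| maple | 4.00 | 7.4 | 3.5 |
| maple | 6.00 | 10.2 | 3.8 |
| maple | 10.0 | 12.5 | 4.1 |
| maple | 12.0 | 13.2 | 3.0 |
| elm | 0.250 | 11.5 | 39.8 |
| elm | 0.333 | 13.9 | 39.1 |
| elm | 0.500 | 15.8 | 38.5 |
| elm | 0.833 | 16.4 | 36.4 |
| elm | 1.25 | 17.8 | 37.3 |
| elm | 2.08 | 17.6 | 37.4 |
| elm | 3.00 | 17.9 | 38.1 |
| ash | 1.04 | 7.6 | 3.2 |
| ash | 4.00 | 12.5 | 2.6 |
| ash | 6.00 | 13.9 | 3.4 |
| ash | 8.00 | 15.9 | 3.5 |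
| ash | 12.0 | 15.4 | 3.3 |

(readings scatter by 0.5 percentage points)

- the flask that comes out highest in amount of Q, in percent of the L charged, or "all alike" when all lie within 1.5 percentage points (beta / eta / gamma / all alike)
- Q at the end, in percent of the L charged, beta
- Q at the end, in percent of the L charged, eta
- Q at the end, in percent of the L charged, gamma

- the earlier runs were read with a standard deviation of 0.5 percentage points

The elm run gives 0.470 for the plateau ratio, Q divided by the L left, on its last two readings. The ash run at 60 °C reads 4.60, ten times as much. On a van't Hoff line that fall is a heat of 76.5 kJ mol⁻¹, which puts the ratio at 115 °C near 0.0920.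

Turned round, the question is what gamma would need in order to top elm's plateau of 17.8%, which beta should share at the same temperature. Even with nothing standing outside L and Q, gamma's ratio would have to reach 0.216, and the reckoned ratio falls short of that by a factor of 2.35. Elm does show a rest, since its L and Q sum to 56.0%. This reckoning therefore puts gamma's Q below 8.42%, under elm's plateau, and so sets gamma below beta. That ceiling does not bind eta, whose ratio on the same line is 3.06, and the reckoning gives no figure for eta. The ash run, colder than eta and with more L, reads Q 12.5% after 4.00 d, less than elm's plateau, and on that reading alone the reckoning leans to beta over eta.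

The forecast names gamma, with beta 17.9%, eta 13.8% and gamma 19.5%, from an “extrapolated plateau about 19.5%, assuming E survives”. On gamma it differs from the reckoning above.

The flasks give beta 17.9%, eta 14.2% and gamma 6.98%, so beta comes out highest.

    L + E ⇌ Q + E, rate k1*[L]*[E] forward; the back reaction follows from the equilibrium constant (K = 0.480, k = 0.210 M⁻¹ s⁻¹, Ea = 45.0 kJ mol⁻¹, ΔH = −81.0 kJ mol⁻¹)
    Q + E ⇌ J + E, rate k2*[E]*[Q] forward; the back reaction follows from the equilibrium constant (K = 2.50, k = 0.0870 M⁻¹ s⁻¹, Ea = 66.0 kJ mol⁻¹, ΔH = −21.0 kJ mol⁻¹)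
    J ⇌ L (k = 1.40 × 10⁻⁴ s⁻¹, Ea = 112 kJ mol⁻¹)
    E ⇌ G (K = 0.580, k = 1.30 × 10⁻⁴ s⁻¹, Ea = 117 kJ mol⁻¹, ΔH = 16.0 kJ mol⁻¹)
    (constants at 90 °C)

In gamma the relaxation half-lives, 0.385 h for L with Q and 0.194 d for Q with J, are short against the 3.0 d of the run, and Q already stands at 6.98% after 1.50 d, the mark of thermodynamic control; its plateau ratio is 0.0853. From 0.470 the same van't Hoff line gives 0.238 at 100 °C, and a flask like gamma kept there ends with Q 13.6% and L 58.2%, a ratio of 0.234.

The numbers in the tables are calculated for an exercise.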